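Remark on the chemistry: C7, C9 and Ca are stereocentres only while they carry silicon, so every compound that contains them is handled as a mixture of diastereomers and no step is asked to control them.

## Analysis of the target

The target is a bibenzyl: a 3-methoxyphenyl ring B is joined through a CH2–CH2 bridge (Cb on ring B, Ca on ring A) to a hexasubstituted benzene ring A. Going round ring A, C1 carries the bridge, C2, C4 and C6 carry 4-hydroxybenzyl groups (benzylic carbons C7, C8 and C9), C3 carries a free hydroxyl and C5 a methoxy group. There is no stereocentre, so any stereocentre met on the way is temporary. The sensitive groups are the four phenols; three of them are 4-hydroxybenzyl units that oxidise easily to quinone methides, so they travel as benzyl ethers and the ring A phenol is released only at the end. The synthesis is hard for two reasons: all six positions of ring A are substituted, and the substituent pattern is symmetric (C2/C6, C3/C5) except that one of the two oxygens is methylated. A stepwise aromatic route must therefore place three benzyl groups between other substituents and tell two equivalent oxygens apart. The strategy rests on reading ring A as three two-carbon units, C1–C2, C3–C4 and C5–C6, each of which is an alkyne that already bears the two substituents of its positions. Ca, C7 and C9 are benzylic to ring A and the C3 substituent is an oxygen, so two silicon atoms (C9–Si–Ca and C7–Si–O) can hold the three alkynes in order and can later be replaced by hydrogen.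

## Retrosynthetic reasoning

**28 from 27.** The three O–benzyl bonds of the 4-hydroxybenzyl groups are cut last. Benzyl ethers survive organolithium reagents, fluoride and the metal-catalysed steps, and hydrogenolysis leaves the two methyl ethers and the bibenzyl bridge alone.

**27 from 26.** The C3–OH bond and one C–H bond each at C7, C9 and Ca are replaced by bonds to two silicon atoms, one bridging O(C3) and C7, the other bridging C9 and Ca. These are the only places where a tether can be removed without trace: the Si–O bond gives the phenol, and each C–Si bond is benzylic to ring A, so fluoride can expel carbon as a stabilised anion that takes up a proton. This leads back to 26, in which ring A is clamped into two five-membered silicon rings.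

**26 from 25 (key disconnection).** Ring A is opened at C6–C1, C2–C3 and C4–C5, which returns the alkynes C5≡C6, C1≡C2 and C3≡C4 of triyne 25. Cutting ring bonds rather than bonds to substituents removes the problem of loading six groups onto a benzene ring. C5 already carries the methoxy group and C3 the oxygen that becomes the phenol, so the two oxygens are never equivalent. The forward reaction has to join three tethered alkynes, two of them alkynyl ethers, in one order only; the three-atom tethers leave no other order open.

**25 from 22 and 24.** The Si–O bond of the silyl ynol ether is cut to chlorosilane 22 and ynolate 24. It is made last because it is the most fragile bond in 25. The silicon substituents are fixed here. A small dialkylsilyl group on an ynolate ends up on carbon or migrates there later, whereas hindered silyl chlorides react at oxygen and give ynol ethers that can be handled. The oxygen-bound silicon therefore carries two isopropyl groups, and the all-carbon tether keeps two methyl groups.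

**24 from 19, 19 from 18 and 6, 22 from 17 and 20.** Ynolate 24 is the oxygen-transfer product of acetylide 23, which comes from arylpropyne 19; 19 is cut at its C(sp)–C(sp3) bond to 18 and bromide 6. The C7–Si bond of 22 is cut to anion 21 and dichlorosilane 20. C7 of 17 is an unhindered benzylic and propargylic CH2, the most accessible acidic site of 17. The forward step must silylate 21 at C7 and not at the allenyl terminus C1, which the branched carbon Ca shields.

**17 from 15 and 6, 15 from 14.** The C2–C7 bond is cut to the terminal alkyne 15 and another molecule of 6; the magnesium acetylide 16 is formed without touching the C–H bonds at C9 and Ca. 15 is 14 without its trimethylsilyl cap.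

**14 from 10 and 13.** The C6–C9 bond is cut between the methoxyethynyl unit, delivered as stannane 13 (from 11 through 12), and the benzylic bromide 10. The shorter-looking plan, deprotonation next to a methoxyalkyne followed by silylation, is set aside. That anion is an oxygen-substituted allenyl anion, and such anions take electrophiles at the carbon that bears oxygen, which would put silicon on C5 instead of C9. With C9 as the electrophile in a palladium-catalysed coupling the ambiguity cannot arise, and the acid-sensitive ynol ether meets only neutral conditions.

**10 from 8 and 6, 8 from 4 and 5, 4 from 1 and 2.** The C9–Si bond is cut to chlorosilane 8 and carbenoid 9, formed from 6 in the presence of 8; this brings in C9 together with the bromine needed for the coupling. The Ca–Si bond of 8 is cut to anion 7 and 5. Ca is silylated at the stage of the silyl-capped alkyne 4 for two reasons. The trimethylsilyl group on the alkyne terminus steers the chlorosilane to the propargylic carbon. C7 also does not exist yet; once the benzyl group is on C2, its CH2 would be deprotonated before Ca. The Ca–Cb bond of 4 is cut to propargyl anion 3 (from 1) and benzylic bromide 2, which avoids an acetylide displacement on a 2-arylethyl halide that could eliminate.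

## Alternatives that were turned down

**Alternative 1:** The two bridge bonds C1–Ca and Cb–ring B are cut together, leaving the fully substituted ring A triflate A2, vinylboronic acid pinacol ester A3 and 3-methoxyphenyllithium A4. Forward, A3 and A4 combine at boron; palladium inserted into the C1–O bond of A2 activates the vinyl group, the aryl group shifts from boron to Cb and reductive elimination joins C1 to Ca, giving the benzylic boronate A1. Protodeboronation and debenzylation would finish.
- For: the key step is a known reaction type for aryl triflates, it is convergent, and ring B and the bridge arrive in one late step. On precedent of the key step this alternative is stronger than the chosen route.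
- Against: the triflate carbon of A2 is flanked by benzyl groups at C2 and C6, so oxidative addition and above all the metallate shift at a crowded palladium centre are slowed, and direct aryl transfer or simple vinylation can take over. A boron-bearing stereocentre at Cb is made only to be removed. The real difficulty, ring A with six substituents and three distinguished oxygens (C1–OTf, C3–OBn, C5–OMe), is left to a long stepwise arene synthesis of A2.
- Comparison: the chosen strategy gives up the better precedent, and in return builds ring A with all substituents in fixed order and with differentiated oxygens in the step that defines the route.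

**Alternative 2:** Ring A is cut at C1–C2 to the acyclic triketone A6, in which a cinnamoyl carbonyl is the future C1 and the CH2 beyond the last carbonyl is the future C2. Forward, base makes that CH2 add to the cinnamoyl carbonyl, and dehydration and enolisation give the stilbene resorcinol A5. Mono-methylation and hydrogenation (alkene and benzyl ethers together) would follow.
- For: it is biomimetic, needs no precious metal for ring formation, and the hydrogenation endgame does two jobs at once. In step economy and simplicity of reagents it is as strong as or stronger than the chosen route.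
- Against: A6 has several enolisable positions and an enone. Michael addition onto the cinnamoyl unit, ring closure through oxygen and the alternative Claisen-type closure compete with the wanted aldol. A6 itself requires three controlled C-acylations and two C-benzylations of a poly-β-carbonyl chain. A5 is a symmetric resorcinol whose two hydroxyls, each between two benzyl groups, are equivalent, so the single methyl ether can only be made statistically.
- Comparison: the chosen strategy is longer, but the methoxy group enters on an alkyne carbon and the other oxygen as a silyl ether, so no desymmetrisation is needed, and the ring closure has one possible outcome.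

**Alternative 3:** C2–C7, C6–C9 and C1–Ca are cut from the aryl iodide A8, which has hydrogens at C2 and C6. Forward, palladium together with norbornene A11 benzylates both ortho C–H positions with 4-(benzyloxy)benzyl chloride A9, and the sequence ends with an ipso Heck reaction with 3-methoxystyrene A10, giving stilbene A7. Hydrogenation would finish.
- For: three C–C bonds form in one operation from a simple iodide and two cheap partners. On convergence and step count this is the strongest of all four plans.
- Against: each C–H bond to be palladated lies between the iodide carbon and an alkoxy group (C3–OBn, C5–OMe). A meta substituent normally shuts down the neighbouring ortho position in this chemistry, and here both are affected. The final Heck step must then occur at a carbon between two new benzyl groups. Early Heck termination and mono-benzylation are the expected leaks. A8 still needs a differentiated 1,3-dioxygenated arene.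
- Comparison: the chosen strategy does not functionalise any hindered aromatic C–H bond; all ring bonds are formed from alkynes, and the cost is a longer preparation of the precursor.

Key step: step 9

## Route

Step 1
Reactants: 1 trimethyl(prop-1-yn-1-yl)silane; 2 3-methoxybenzyl bromide
Product: 4 [4-(3-methoxyphenyl)but-1-yn-1-yl]trimethylsilane, via 3-lithio-1-(trimethylsilyl)propyne 3 (not isolated)
Conditions: n-BuLi, THF, −78 → −20 °C; then 2, −78 °C → rt
Reagents that add atoms: none
Why: Propargylic lithiation of 1 gives anion 3, which is alkylated by the reactive benzylic bromide at the propargylic carbon (SN2); the silyl group on the alkyne terminus disfavours attack at the allenyl end.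

Step 2
Reactants: 4 [4-(3-methoxyphenyl)but-1-yn-1-yl]trimethylsilane; 5 dichlorodimethylsilane; 6 4-(benzyloxy)benzyl bromide
Product: 10 (α-bromobenzyl)silane {[4-(benzyloxy)phenyl](bromo)methyl}[1-(3-methoxyphenyl)-4-(trimethylsilyl)but-3-yn-2-yl]dimethylsilane (mixture of diastereomers), via lithiated alkyne 7 (not isolated), via chlorosilane 8 (not isolated), via α-bromobenzyllithium 9 (not isolated)
Conditions: s-BuLi, THF, −78 °C; added to 5 (5 equiv), THF, −78 °C → rt; volatiles removed in vacuo; then 6, LiN(iPr)2, THF, −78 °C
Reagents that add atoms: none
Why: The propargylic CH2 of 4 is its most acidic site, and anion 7 is silylated at that carbon because the alkyne terminus is blocked by SiMe3 (propargylic lithiation–silylation of 1-silylalkynes); excess 5 limits the reaction to one Si–Cl bond. Deprotonation of 6 in the presence of 8 gives carbenoid 9, which should be trapped at silicon before it attacks unreacted 6 (in situ silylation of α-lithiated benzyl halides). The two stereocentres form without control, which does not matter.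

Step 3
Reactants: 11 chloroacetaldehyde dimethyl acetal
Product: 13 tributyl(methoxyethynyl)stannane, via lithium methoxyacetylide 12 (not isolated)
Conditions: LiNEt2 (3 equiv), THF, 0 °C; then Bu3SnCl, 0 °C → rt
Reagents that add atoms: tributyltin chloride, CCCC[Sn](Cl)(CCCC)CCCC
Why: Loss of methanol and HCl from the chloroacetal and deprotonation give 12, and substitution at tin gives the stannane (standard preparation of alkoxyethynylstannanes), which can be distilled free of amine and alkoxide.

Step 4
Reactants: 10 (α-bromobenzyl)silane; 13 tributyl(methoxyethynyl)stannane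
Product: 14 {1-[4-(benzyloxy)phenyl]-3-methoxyprop-2-yn-1-yl}[1-(3-methoxyphenyl)-4-(trimethylsilyl)but-3-yn-2-yl]dimethylsilane (mixture of diastereomers)
Conditions: Pd(PPh3)4 (5 mol %), THF, 60 °C
Reagents that add atoms: none
Why: Stille coupling: zerovalent palladium inserts into the benzylic C–Br bond, the alkynyl group is transferred from tin and C(sp3)–C(sp) reductive elimination forms C9–C6. The palladium-bound carbon carries no β-hydrogen, and the neutral conditions spare the ynol ether and the silylalkyne.

Step 5
Reactants: 14 silyl-capped diyne
Product: 15 {1-[4-(benzyloxy)phenyl]-3-methoxyprop-2-yn-1-yl}[1-(3-methoxyphenyl)but-3-yn-2-yl]dimethylsilane (mixture of diastereomers)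
Conditions: K2CO3 (cat.), MeOH/THF, 0 °C
Reagents that add atoms: none
Why: Methanolysis of the exposed C(sp)–SiMe3 bond should be much faster than attack on the silicon atom between the two secondary carbons C9 and Ca; ynol ethers are stable to mild base.

Step 6
Reactants: 15 terminal alkyne; 6 4-(benzyloxy)benzyl bromide
Product: 17 {1-[4-(benzyloxy)phenyl]-3-methoxyprop-2-yn-1-yl}{5-[4-(benzyloxy)phenyl]-1-(3-methoxyphenyl)pent-3-yn-2-yl}dimethylsilane (mixture of diastereomers), via alkynylmagnesium bromide 16 (not isolated)
Conditions: EtMgBr (1.0 equiv), THF, 0 → 40 °C; then CuBr·SMe2 (10 mol %), 6, THF, 50 °C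
Reagents that add atoms: none
Why: EtMgBr removes only the acetylenic proton (C9–H and Ca–H are too weakly acidic for a Grignard reagent) and is used up before copper is added, so no alkyl Grignard reagent is left to add to the ynol ether. Copper-catalysed coupling of alkynyl Grignard reagents with benzylic bromides is a standard route to 1-aryl-2-alkynes.

Step 7
Reactants: 18 ethynylmagnesium bromide; 6 4-(benzyloxy)benzyl bromide
Product: 19 1-(benzyloxy)-4-(prop-2-yn-1-yl)benzene
Conditions: 18 (3 equiv), CuBr·SMe2 (5 mol %), THF, 0 → 40 °C
Reagents that add atoms: none
Why: Copper-catalysed benzylation of an alkynyl Grignard reagent; excess 18 suppresses a second benzylation, and the mild conditions avoid isomerisation to the allene.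

Step 8
Reactants: 17 internal alkyne; 20 dichlorodiisopropylsilane; 19 1-(benzyloxy)-4-(prop-2-yn-1-yl)benzene
Product: 25 triyne carrying the C9–SiMe2–Ca tether and the C7–Si(iPr)2–O tether to the ynol ether of 19 (mixture of diastereomers), via C7-lithiated alkyne 21 (not isolated), via C7-chlorosilane 22 (not isolated), via lithium acetylide 23 (not isolated), via lithium ynolate 24 (not isolated)
Conditions: 17, n-BuLi, THF, −78 °C; 20 (4 equiv), −78 → 0 °C; volatiles removed in vacuo; separately 19, n-BuLi, THF, −78 °C, then LiOOt-Bu (from t-BuOOH, LiN(SiMe3)2), −78 → 0 °C; solutions combined, THF, 0 °C → rt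
Reagents that add atoms: tert-butyl hydroperoxide, CC(C)(C)OO
Why: n-BuLi removes an unhindered benzylic and propargylic C7 proton of 17 under kinetic control, and the bulky dichlorosilane attacks anion 21 at C7 rather than at the allenyl terminus C1, which carries the branched carbon Ca (propargylic lithiation–silylation). Oxygen transfer from LiOOt-Bu to acetylide 23 gives ynolate 24, and hindered chlorosilanes silylate ynolates at oxygen, so the diisopropylsilyl group should give a stable silyl ynol ether.

Step 9
Reactants: 25 triyne
Product: 26 cyclotrimer: ring A fused to a 2,2-diisopropyl-2,3-dihydro-1,2-benzoxasilole ring and a 2,2-dimethyl-2-silaindane ring (mixture of diastereomers)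
Conditions: RhCl(PPh3)3 (10 mol %), toluene (0.01 M), 90 °C
Reagents that add atoms: none
Why: Proposed new method: monovalent rhodium, after loss of phosphine, binds the methoxyalkyne and the central alkyne of 25 and couples them oxidatively to a rhodacyclopentadiene (bond C6–C1), the tethered silyloxyalkyne inserts (bond C2–C3) and reductive elimination (bond C4–C5) releases the arene; the closest known reaction type is the RhCl(PPh3)3- or CpCo(CO)2-mediated [2+2+2] cyclotrimerisation of triynes held by removable silicon tethers, which has not been shown for a triyne whose outer alkynes are a methyl ynol ether and a silyl ynol ether. Ring A closes as the six-membered ring of the [2+2+2] event itself. The silaindane ring (C6, C9, Si, Ca, C1) closes in the oxidative coupling, where the three-atom tether makes the fused five-membered ring the natural outcome, as in 1,6-diyne couplings. The oxasilole ring (C2, C7, Si, O, C3) closes when the last alkyne, held by the second three-atom tether, inserts into the Rh–C2 bond. No stereocentre is created; the silicon-bearing centres C9, Ca and C7 are carried through as a mixture and are erased in step 10. The step needs a single substituent order and intramolecular rather than intermolecular coupling: the order is fixed because each alkyne can only bond to its tethered neighbours, and high dilution together with the two short tethers favours the intramolecular path. The electron-rich alkynyl ethers should bind rhodium well, the bulky diisopropylsilyl group holds back migration of silicon from oxygen to carbon, and the neutral chloride complex has no Lewis acidic site that would hydrate the ynol ethers.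

Step 10
Reactants: 26 cyclotrimer
Product: 27 2,4,6-tris[4-(benzyloxy)benzyl]-3-methoxy-5-[2-(3-methoxyphenyl)ethyl]phenol
Conditions: Bu4NF (excess), THF/DMF, H2O (few equiv), 70 °C; aqueous NH4Cl work-up
Reagents that add atoms: none
Why: Fluoride attacks both silicon atoms: the Si–O bond opens first, and each C–Si bond is then cleaved from a pentacoordinate fluorosilicate because the departing carbanion is benzylic to ring A (doubly benzylic at C7 and C9). Water protonates the carbanions, so all three temporary stereocentres become CH2 (fluoride-induced protodesilylation of benzylic silanes).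

Step 11
Reactants: 27 tri-O-benzyl ether
Product: 28 2,4,6-tris(4-hydroxybenzyl)-3-methoxy-5-[2-(3-methoxyphenyl)ethyl]phenol (target)
Conditions: H2 (1 atm), Pd/C, EtOAc/EtOH, rt
Reagents that add atoms: none
Why: Hydrogenolysis of the three benzyl aryl ethers; the methyl ethers, the bibenzyl bridge and the diarylmethane CH2 groups are inert under these conditions.

## Compound list

1 | trimethyl(prop-1-yn-1-yl)silane (1-(trimethylsilyl)propyne) | CC#C[Si](C)(C)C | starting material
2 | 1-(bromomethyl)-3-methoxybenzene (3-methoxybenzyl bromide) | COc1cccc(CBr)c1 | starting material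
3 | [3-(trimethylsilyl)prop-2-yn-1-yl]lithium (not isolated) | [Li]CC#C[Si](C)(C)C | intermediate
4 | [4-(3-methoxyphenyl)but-1-yn-1-yl]trimethylsilane | COc1cccc(CCC#C[Si](C)(C)C)c1 | intermediate
5 | dichlorodimethylsilane | C[Si](C)(Cl)Cl | starting material
6 | 1-(benzyloxy)-4-(bromomethyl)benzene (4-(benzyloxy)benzyl bromide) | BrCc1ccc(OCc2ccccc2)cc1 | starting material
7 | [1-(3-methoxyphenyl)-4-(trimethylsilyl)but-3-yn-2-yl]lithium, 4 lithiated at Ca (not isolated) | COc1cccc(CC([Li])C#C[Si](C)(C)C)c1 | intermediate
8 | chloro[1-(3-methoxyphenyl)-4-(trimethylsilyl)but-3-yn-2-yl]dimethylsilane, racemic (not isolated) | COc1cccc(CC(C#C[Si](C)(C)C)[Si](C)(C)Cl)c1 | intermediate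
9 | {[4-(benzyloxy)phenyl](bromo)methyl}lithium (not isolated) | [Li]C(Br)c1ccc(OCc2ccccc2)cc1 | intermediate
10 | {[4-(benzyloxy)phenyl](bromo)methyl}[1-(3-methoxyphenyl)-4-(trimethylsilyl)but-3-yn-2-yl]dimethylsilane, mixture of diastereomers | COc1cccc(CC(C#C[Si](C)(C)C)[Si](C)(C)C(Br)c2ccc(OCc3ccccc3)cc2)c1 | intermediate
11 | 2-chloro-1,1-dimethoxyethane (chloroacetaldehyde dimethyl acetal) | COC(CCl)OC | starting material
12 | lithium methoxyacetylide (not isolated) | [Li]C#COC | intermediate
13 | tributyl(methoxyethynyl)stannane | CCCC[Sn](CCCC)(CCCC)C#COC | intermediate
14 | {1-[4-(benzyloxy)phenyl]-3-methoxyprop-2-yn-1-yl}[1-(3-methoxyphenyl)-4-(trimethylsilyl)but-3-yn-2-yl]dimethylsilane, mixture of diastereomers | COC#CC(c1ccc(OCc2ccccc2)cc1)[Si](C)(C)C(Cc1cccc(OC)c1)C#C[Si](C)(C)C | intermediate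
15 | {1-[4-(benzyloxy)phenyl]-3-methoxyprop-2-yn-1-yl}[1-(3-methoxyphenyl)but-3-yn-2-yl]dimethylsilane, mixture of diastereomers | COC#CC(c1ccc(OCc2ccccc2)cc1)[Si](C)(C)C(Cc1cccc(OC)c1)C#C | intermediate
16 | bromomagnesium acetylide of 15 (not isolated) | COC#CC(c1ccc(OCc2ccccc2)cc1)[Si](C)(C)C(Cc1cccc(OC)c1)C#C[Mg]Br | intermediate
17 | {1-[4-(benzyloxy)phenyl]-3-methoxyprop-2-yn-1-yl}{5-[4-(benzyloxy)phenyl]-1-(3-methoxyphenyl)pent-3-yn-2-yl}dimethylsilane, mixture of diastereomers | COC#CC(c1ccc(OCc2ccccc2)cc1)[Si](C)(C)C(Cc1cccc(OC)c1)C#CCc1ccc(OCc2ccccc2)cc1 | intermediate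
18 | ethynylmagnesium bromide | C#C[Mg]Br | starting material
19 | 1-(benzyloxy)-4-(prop-2-yn-1-yl)benzene | C#CCc1ccc(OCc2ccccc2)cc1 | intermediate
20 | dichlorodi(propan-2-yl)silane (dichlorodiisopropylsilane) | CC(C)[Si](Cl)(Cl)C(C)C | starting material
21 | 17 lithiated at C7 (not isolated) | COC#CC(c1ccc(OCc2ccccc2)cc1)[Si](C)(C)C(Cc1cccc(OC)c1)C#CC([Li])c1ccc(OCc2ccccc2)cc1 | intermediate
22 | 17 carrying a chlorodiisopropylsilyl group at C7 (not isolated) | COC#CC(c1ccc(OCc2ccccc2)cc1)[Si](C)(C)C(Cc1cccc(OC)c1)C#CC(c1ccc(OCc2ccccc2)cc1)[Si](Cl)(C(C)C)C(C)C | intermediate
23 | {3-[4-(benzyloxy)phenyl]prop-1-yn-1-yl}lithium (not isolated) | [Li]C#CCc1ccc(OCc2ccccc2)cc1 | intermediate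
24 | lithium 3-[4-(benzyloxy)phenyl]prop-1-yn-1-olate (not isolated) | [Li]OC#CCc1ccc(OCc2ccccc2)cc1 | intermediate
25 | triyne: 17 carrying at C7 a diisopropylsilyl group whose oxygen substituent is the 3-[4-(benzyloxy)phenyl]prop-1-yn-1-yloxy group; mixture of diastereomers | COC#CC(c1ccc(OCc2ccccc2)cc1)[Si](C)(C)C(Cc1cccc(OC)c1)C#CC(c1ccc(OCc2ccccc2)cc1)[Si](C(C)C)(C(C)C)OC#CCc1ccc(OCc2ccccc2)cc1 | intermediate
26 | cyclotrimer: ring A (C5 OMe, C4 4-(benzyloxy)benzyl) fused at C2–C3 to a 2,2-diisopropyl-2,3-dihydro-1,2-benzoxasilole ring (O on C3, C7 bearing 4-(benzyloxy)phenyl) and at C6–C1 to a 2,2-dimethyl-2-silaindane ring (C9 bearing 4-(benzyloxy)phenyl, Ca bearing 3-methoxybenzyl); mixture of diastereomers | COc1c(Cc2ccc(OCc3ccccc3)cc2)c2O[Si](C(C)C)(C(C)C)C(c3ccc(OCc4ccccc4)cc3)c2c2c1C(c1ccc(OCc3ccccc3)cc1)[Si](C)(C)C2Cc1cccc(OC)c1 | intermediate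
27 | 2,4,6-tris[4-(benzyloxy)benzyl]-3-methoxy-5-[2-(3-methoxyphenyl)ethyl]phenol | COc1cccc(CCc2c(Cc3ccc(OCc4ccccc4)cc3)c(O)c(Cc3ccc(OCc4ccccc4)cc3)c(OC)c2Cc2ccc(OCc3ccccc3)cc2)c1 | intermediate
28 | 2,4,6-tris(4-hydroxybenzyl)-3-methoxy-5-[2-(3-methoxyphenyl)ethyl]phenol | COc1cccc(CCc2c(Cc3ccc(O)cc3)c(O)c(Cc3ccc(O)cc3)c(OC)c2Cc2ccc(O)cc2)c1 | target

## Step count and least certain steps

Total: 11 steps. Longest linear sequence: 9 steps (1, 2, 4, 5, 6, 8, 9, 10, 11); steps 3 and 7 are side branches.

**Step 9 (key step).** Most likely failure: the silyl ynol ether is lost before the third alkyne inserts, by metal-induced migration of silicon from oxygen to carbon or by oligomerisation of the electron-rich alkynyl ethers; the crowded metallacycle may also stall because the arene is hexasubstituted. Fallback, from 25 back to 26, in two known stages instead of one catalytic event: 25 is treated with Cp2ZrBu2 (from Cp2ZrCl2 and n-BuLi, THF, −78 °C → rt), which couples the methoxyalkyne and the central alkyne to the silicon-bridged zirconacyclopentadiene F1. NiBr2(PPh3)2 (1 equiv, rt → 50 °C) then takes the diene over from zirconium, the tethered silyloxyalkyne inserts at divalent nickel and reductive elimination gives 26. Should zirconium couple the central alkyne with the silyloxyalkyne instead, insertion of the remaining alkyne leads to the same arene. Both stages are known reaction types (zirconocene coupling of tethered diynes; nickel-mediated benzene formation from zirconacyclopentadienes and a third alkyne).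

**Step 2.** Most likely failure: carbenoid 9 attacks unreacted 6 (self-condensation towards a stilbene) faster than it is trapped by the hindered chlorosilane 8, or the amide base deprotonates 8 at Ca. Fallback, from 8 back to 10, with a stable α-oxygenated benzyllithium in place of the carbenoid: 4-(benzyloxy)benzyl N,N-diisopropylcarbamate F2, available in one step from the corresponding benzyl alcohol, is lithiated with s-BuLi/TMEDA at −78 °C and silylated with 8 to give the α-silyl carbamate F3. LiAlH4 removes the carbamoyl group to give the α-silyl benzylic alcohol F4, which is kept as its aluminium alkoxide until a cold acidic quench so that silicon does not migrate to oxygen. CBr4/PPh3 then converts the alcohol into 10.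

**Step 8.** Most likely failure: proton removal at C9 (thermodynamically more acidic because of its silicon) instead of C7, or silylation of 21 at the allenyl terminus; the hindered chlorosilane 22 may also be consumed by tert-butoxide rather than by ynolate 24. Fallback, from 15 back to 25, forming the C2–C7 bond with silicon already on C7: 6 is deprotonated with LiN(iPr)2 at −78 °C in the presence of 20 to give {[4-(benzyloxy)phenyl](bromo)methyl}chlorodiisopropylsilane F5. Ynolate 24 is silylated at oxygen by this chlorosilane to give the bromide-bearing silyl ynol ether F6. 15 is stannylated at its terminal alkyne with Bu3SnOMe to give the alkynylstannane F7. Pd(PPh3)4 then couples F6 and F7 as in step 4 to give 25, and no strong base meets the C9–H bond.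

**Step 4.** Most likely failure: slow oxidative addition or transmetalation at the hindered α-silyl benzylic carbon, so that reduction or homocoupling of the bromide takes over. Fallback, from 10 and 13 back to 14, by direct substitution instead of catalysis: MeLi cleaves 13 at tin and regenerates 12 free of amine and alkoxide, and 12 displaces bromide from 10 in THF/DMPU at −78 → 0 °C (SN2 at a benzylic carbon that cannot eliminate). No new compound is needed.

**Step 10.** Most likely failure: incomplete protodesilylation at Ca, the only C–Si bond that is singly benzylic, so that the reaction stops at a fluorosilane. Fallback, from 26 to 28: Bu4NF at rt cleaves the Si–O bond and the two doubly benzylic C–Si bonds and leaves the benzylic fluorosilane F8. Tamao oxidation (H2O2, KF, KHCO3, THF/MeOH) turns its C–Si bond into a C–O bond and gives the benzylic alcohol F9. Hydrogenation over Pd/C with a trace of HCl then removes the benzylic hydroxyl together with the three benzyl ethers and gives 28 directly.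

## Further compounds

F1 | step 9 | zirconacyclopentadiene of 25: Cp2Zr bonded to C5 and C2, C6–C1 bond and silacyclopentene ring closed, silyloxyalkyne still free | COC1=C2C(c3ccc(OCc4ccccc4)cc3)[Si](C)(C)C(Cc3cccc(OC)c3)C2=C(C(c2ccc(OCc3ccccc3)cc2)[Si](C(C)C)(C(C)C)OC#CCc2ccc(OCc3ccccc3)cc2)[Zr]1(C1C=CC=C1)C1C=CC=C1
F2 | step 2 | 4-(benzyloxy)benzyl N,N-diisopropylcarbamate | CC(C)N(C(C)C)C(=O)OCc1ccc(OCc2ccccc2)cc1
F3 | step 2 | α-silyl carbamate: 10 with OC(O)N(iPr)2 in place of Br | COc1cccc(CC(C#C[Si](C)(C)C)[Si](C)(C)C(OC(=O)N(C(C)C)C(C)C)c2ccc(OCc3ccccc3)cc2)c1
F4 | step 2 | α-silyl benzylic alcohol: 10 with OH in place of Br | COc1cccc(CC(C#C[Si](C)(C)C)[Si](C)(C)C(O)c2ccc(OCc3ccccc3)cc2)c1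
F5 | step 8 | {[4-(benzyloxy)phenyl](bromo)methyl}chlorodiisopropylsilane | BrC(c1ccc(OCc2ccccc2)cc1)[Si](Cl)(C(C)C)C(C)C
F6 | step 8 | {[4-(benzyloxy)phenyl](bromo)methyl}diisopropylsilyl ynol ether of 19 | BrC(c1ccc(OCc2ccccc2)cc1)[Si](C(C)C)(C(C)C)OC#CCc1ccc(OCc2ccccc2)cc1
F7 | step 8 | tributylstannyl acetylide of 15 | COC#CC(c1ccc(OCc2ccccc2)cc1)[Si](C)(C)C(Cc1cccc(OC)c1)C#C[Sn](CCCC)(CCCC)CCCC
F0 | step 4 | none | none
F8 | step 10 | 27 carrying a fluorodimethylsilyl group at Ca | COc1cccc(CC(c2c(Cc3ccc(OCc4ccccc4)cc3)c(O)c(Cc3ccc(OCc4ccccc4)cc3)c(OC)c2Cc2ccc(OCc3ccccc3)cc2)[Si](C)(C)F)c1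
F9 | step 10 | 27 carrying a hydroxyl group at Ca | COc1cccc(CC(O)c2c(Cc3ccc(OCc4ccccc4)cc3)c(O)c(Cc3ccc(OCc4ccccc4)cc3)c(OC)c2Cc2ccc(OCc3ccccc3)cc2)c1
A1 | alternative 1 | racemic pinacol boronate at Cb of the tetra-O-benzyl target | COc1cccc(C(Cc2c(Cc3ccc(OCc4ccccc4)cc3)c(OCc3ccccc3)c(Cc3ccc(OCc4ccccc4)cc3)c(OC)c2Cc2ccc(OCc3ccccc3)cc2)B2OC(C)(C)C(C)(C)O2)c1
A2 | alternative 1 | 3-(benzyloxy)-2,4,6-tris[4-(benzyloxy)benzyl]-5-methoxyphenyl triflate | O=S(=O)(Oc1c(Cc2ccc(OCc3ccccc3)cc2)c(OCc2ccccc2)c(Cc2ccc(OCc3ccccc3)cc2)c(OC)c1Cc1ccc(OCc2ccccc2)cc1)C(F)(F)F
A3 | alternative 1 | vinylboronic acid pinacol ester | C=CB1OC(C)(C)C(C)(C)O1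
A4 | alternative 1 | 3-methoxyphenyllithium | [Li]c1cccc(OC)c1
A5 | alternative 2 | 2,4,6-tris[4-(benzyloxy)benzyl]-5-[(E)-2-(3-methoxyphenyl)ethenyl]benzene-1,3-diol | COc1cccc(/C=C/c2c(Cc3ccc(OCc4ccccc4)cc3)c(O)c(Cc3ccc(OCc4ccccc4)cc3)c(O)c2Cc2ccc(OCc3ccccc3)cc2)c1
A6 | alternative 2 | (E)-9-[4-(benzyloxy)phenyl]-4,6-bis[4-(benzyloxy)benzyl]-1-(3-methoxyphenyl)non-1-ene-3,5,7-trione | COc1cccc(/C=C/C(=O)C(Cc2ccc(OCc3ccccc3)cc2)C(=O)C(Cc2ccc(OCc3ccccc3)cc2)C(=O)CCc2ccc(OCc3ccccc3)cc2)c1
A7 | alternative 3 | 1-(benzyloxy)-2,4,6-tris[4-(benzyloxy)benzyl]-3-methoxy-5-[(E)-2-(3-methoxyphenyl)ethenyl]benzene | COc1cccc(/C=C/c2c(Cc3ccc(OCc4ccccc4)cc3)c(OCc3ccccc3)c(Cc3ccc(OCc4ccccc4)cc3)c(OC)c2Cc2ccc(OCc3ccccc3)cc2)c1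
A8 | alternative 3 | 1-(benzyloxy)-2-[4-(benzyloxy)benzyl]-5-iodo-3-methoxybenzene | COc1cc(I)cc(OCc2ccccc2)c1Cc1ccc(OCc2ccccc2)cc1
A9 | alternative 3 | 4-(benzyloxy)benzyl chloride | ClCc1ccc(OCc2ccccc2)cc1
A10 | alternative 3 | 3-methoxystyrene | C=Cc1cccc(OC)c1
A11 | alternative 3 | norbornene | C1=CC2CCC1C2
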